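**Plan**

- Retrosynthesis: the tetrahydrofuran O1–C2 bond is cut and C2 is rejoined to C4, giving a 1-formylcyclopropane. C2 carries the 4-methoxy-substituted aryl ring (donor) and C4 carries C5 as CHO (acceptor), so the C2–C4 bond is a donor–acceptor bond whose ionisation lets the formyl oxygen become O1.
- Further cuts: C4–CH2 (alkylation of a cyclopropyl nitrile anion by the dihydrobenzofuranylmethyl bromide), the cyclopropane (carbene addition within an E-cinnamyl diazoacetate), and in the dihydrobenzofuran C2'–C3' (carbene C–H insertion) and aryl–C3' (ortho-lithiation, oxalate).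
- Forward: the dihydrobenzofuran ring and, separately, the cyclopropane-fused lactone are made first; the fragments are joined by C-alkylation; the dihydrofuran arises by ring expansion and becomes the tetrahydrofuran on hydrogenation.
- Stereochemistry: C2' from the chiral dirhodium carboxylate in the insertion, C3' by base equilibration to trans; C3 from the chiral dirhodium carboxamidate in the cyclopropanation; C2 trans to C3 in the ring expansion; C4 by hydrogen delivery anti to the C3 side chain.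

Key step: step 22

Remark 1: the chiral dirhodium catalyst of step 7 is defined as the enantiomer that gives (2S,3R)-11. The sense of induction of the chiral dirhodium catalyst of step 16 is assumed by analogy with simpler substrates; should it favour the mirror image, its enantiomer is used.
Remark 2: the quaternary cyclopropane carbon made in step 20 is left undefined on purpose in the compounds that carry it, because it becomes sp2 in step 22 and both epimers give the same product.
Shorthand in names: ArA = 3-(benzyloxy)-4-methoxyphenyl; ArB = 4-(benzyloxy)-3-methoxyphenyl; TBDPS = tert-butyldiphenylsilyl; DBF = (2S,3R)-2-ArB-3-(benzyloxymethyl)-4-methoxy-2,3-dihydro-1-benzofuran-6-yl.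

**Dihydrobenzofuran fragment**

Step 1
Reactants: 1 3,5-dimethoxybenzyl alcohol
Product: 2 3,5-dimethoxybenzyl TBDPS ether
Conditions: TBDPSCl, imidazole, DMF, rt
Reagents that add atoms: tert-butyl(chloro)diphenylsilane, CC(C)(C)[Si](Cl)(c1ccccc1)c1ccccc1
Why: Imidazole-promoted silylation of the primary alcohol gives an ether that should withstand the alkyllithium and the boron Lewis acid of the next two steps.

Step 2
Reactants: 2 3,5-dimethoxybenzyl TBDPS ether
Product: 4 ethyl 2-[2,6-dimethoxy-4-(TBDPSO-methyl)phenyl]-2-oxoacetate, via 4-lithio arene 3 (not isolated)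
Conditions: n-BuLi, THF, 0 °C; then cannulated into (CO2Et)2 (3 equiv), THF, −78 °C
Reagents that add atoms: diethyl oxalate, CCOC(=O)C(=O)OCC
Why: Directed ortho-metalation takes place at the position flanked by both methoxy groups, and the aryllithium added to excess oxalate is acylated once to the aryl glyoxylate.

Step 3
Reactants: 4 ethyl 2-[2,6-dimethoxy-4-(TBDPSO-methyl)phenyl]-2-oxoacetate
Product: 5 ethyl 2-[2-hydroxy-6-methoxy-4-(TBDPSO-methyl)phenyl]-2-oxoacetate
Conditions: BCl3 (1.2 equiv), CH2Cl2, −78 → 0 °C; aq. NaHCO3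
Reagents that add atoms: none
Why: Boron held between the ketone oxygen and one ortho methoxy group cleaves only that methyl ether (chelation-controlled demethylation), and the chelated boron phenoxide so formed shields the second methoxy group.

Step 4
Reactants: 6 4-(benzyloxy)-3-methoxybenzyl alcohol
Product: 7 4-(benzyloxy)-3-methoxybenzyl bromide
Conditions: PBr3, Et2O, 0 °C
Reagents that add atoms: phosphorus tribromide, BrP(Br)Br
Why: Bromination of a benzylic alcohol with PBr3 at low temperature leaves the aryl benzyl ether intact; the bromide is used at once.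

Step 5
Reactants: 5 ethyl 2-[2-hydroxy-6-methoxy-4-(TBDPSO-methyl)phenyl]-2-oxoacetate; 7 4-(benzyloxy)-3-methoxybenzyl bromide
Product: 8 ethyl 2-[2-(ArB-methoxy)-6-methoxy-4-(TBDPSO-methyl)phenyl]-2-oxoacetate
Conditions: K2CO3, DMF, rt
Reagents that add atoms: none
Why: Williamson etherification of the acidic ortho-acylphenol with a reactive benzylic bromide under mild carbonate conditions.

Step 6
Reactants: 8 ethyl 2-[2-(ArB-methoxy)-6-methoxy-4-(TBDPSO-methyl)phenyl]-2-oxoacetate
Product: 10 ethyl 2-diazo-2-[2-(ArB-methoxy)-6-methoxy-4-(TBDPSO-methyl)phenyl]acetate, via tosylhydrazone 9 (not isolated)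
Conditions: TsNHNH2, EtOH, 70 °C; then DBU, CH2Cl2, rt
Reagents that add atoms: 4-methylbenzenesulfonohydrazide, Cc1ccc(cc1)S(=O)(=O)NN
Why: Condensation at the electrophilic keto group of the α-keto ester and base-induced loss of sulfinate (Bamford–Stevens-type elimination) is the standard entry to aryl diazoacetates.

Step 7
Reactants: 10 ethyl 2-diazo-2-[2-(ArB-methoxy)-6-methoxy-4-(TBDPSO-methyl)phenyl]acetate
Product: 12 ethyl (2S,3S)-2-ArB-4-methoxy-6-(TBDPSO-methyl)-2,3-dihydro-1-benzofuran-3-carboxylate (2,3-trans), via cis ester 11 (not isolated)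
Conditions: Rh2(PTTL)4 (2 mol %) of the handedness that gives the (2S) product, toluene, −60 °C; then NaOEt (0.2 equiv), EtOH, rt
Reagents that add atoms: none
Why: The divalent rhodium carbene inserts into the ether-activated benzylic C–H bond through a five-membered transition state (intramolecular 1,5 C–H insertion), the ligands of Rh2(PTTL)4 (dirhodium tetrakis[N-phthaloyl-tert-leucinate]) fixing C2 as S in the kinetic cis ester, and ethoxide then epimerises the enolisable C3 to the more stable trans ester.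

Step 8
Reactants: 12 ethyl (2S,3S)-2-ArB-4-methoxy-6-(TBDPSO-methyl)-2,3-dihydro-1-benzofuran-3-carboxylate
Product: 13 [(2S,3R)-2-ArB-4-methoxy-6-(TBDPSO-methyl)-2,3-dihydro-1-benzofuran-3-yl]methanol
Conditions: LiBH4, THF, 0 °C → rt
Reagents that add atoms: none
Why: Borohydride reduction of the ester gives the primary alcohol without touching C3, which is no longer epimerisable afterwards.

Step 9
Reactants: 13 [(2S,3R)-2-ArB-4-methoxy-6-(TBDPSO-methyl)-2,3-dihydro-1-benzofuran-3-yl]methanol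
Product: 14 (2S,3R)-2-ArB-3-(benzyloxymethyl)-4-methoxy-6-(TBDPSO-methyl)-2,3-dihydro-1-benzofuran
Conditions: NaH, BnBr, Bu4NI (cat.), THF–DMF, 0 °C → rt
Reagents that add atoms: benzyl bromide, BrCc1ccccc1
Why: Williamson benzylation gives an ether that survives fluoride, amide base and hydride and falls in the final hydrogenolysis together with the phenolic benzyl groups.

Step 10
Reactants: 14 (2S,3R)-2-ArB-3-(benzyloxymethyl)-4-methoxy-6-(TBDPSO-methyl)-2,3-dihydro-1-benzofuran
Product: 15 [(2S,3R)-2-ArB-3-(benzyloxymethyl)-4-methoxy-2,3-dihydro-1-benzofuran-6-yl]methanol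
Conditions: Bu4NF, THF, rt
Reagents that add atoms: none
Why: Fluoride cleaves the silyl ether selectively in the presence of benzyl ethers.

Step 11
Reactants: 15 [(2S,3R)-2-ArB-3-(benzyloxymethyl)-4-methoxy-2,3-dihydro-1-benzofuran-6-yl]methanol
Product: 16 (2S,3R)-2-ArB-3-(benzyloxymethyl)-6-(bromomethyl)-4-methoxy-2,3-dihydro-1-benzofuran
Conditions: CBr4, PPh3, CH2Cl2, 0 °C
Reagents that add atoms: carbon tetrabromide, BrC(Br)(Br)Br
Why: Appel bromination converts the benzylic alcohol under neutral conditions into the alkylating agent.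

**Cyclopropane fragment**

Step 12
Reactants: 17 3-(benzyloxy)-4-methoxybenzaldehyde
Product: 18 ethyl (E)-3-ArA-prop-2-enoate
Conditions: (EtO)2P(O)CH2CO2Et, NaH, THF, 0 °C → rt
Reagents that add atoms: triethyl phosphonoacetate, CCOC(=O)CP(=O)(OCC)OCC
Why: Horner–Wadsworth–Emmons olefination of an aryl aldehyde gives the E enoate.

Step 13
Reactants: 18 ethyl (E)-3-ArA-prop-2-enoate
Product: 19 (E)-3-ArA-prop-2-en-1-ol
Conditions: i-Bu2AlH (2.2 equiv), CH2Cl2, −78 °C
Reagents that add atoms: none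
Why: 1,2-Reduction of the enoate by the aluminium hydride at low temperature gives the E allylic alcohol.

Step 14
Reactants: 19 (E)-3-ArA-prop-2-en-1-ol
Product: 20 (E)-3-ArA-prop-2-enyl 3-oxobutanoate
Conditions: 2,2,6-trimethyl-4H-1,3-dioxin-4-one, toluene, 110 °C
Reagents that add atoms: 2,2,6-trimethyl-4H-1,3-dioxin-4-one, CC1=CC(=O)OC(C)(C)O1
Why: Thermolysis of the dioxinone releases acetylketene, which acylates the alcohol (acetoacetylation) under neutral conditions that should not ionise the electron-rich cinnamyl system.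

Step 15
Reactants: 20 (E)-3-ArA-prop-2-enyl 3-oxobutanoate
Product: 22 (E)-3-ArA-prop-2-enyl diazoacetate, via diazoacetoacetate 21 (not isolated)
Conditions: 4-AcNHC6H4SO2N3, Et3N, MeCN, rt; then LiOH (aq), rt
Reagents that add atoms: 4-acetamidobenzenesulfonyl azide, CC(=O)Nc1ccc(cc1)S(=O)(=O)N=[N+]=[N-]
Why: Regitz diazo transfer to the active methylene group followed by hydroxide-induced deacetylation is the standard preparation of allylic diazoacetates.

Step 16
Reactants: 22 (E)-3-ArA-prop-2-enyl diazoacetate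
Product: 23 (1R,5S,6S)-6-ArA-3-oxabicyclo[3.1.0]hexan-2-one (aryl exo)
Conditions: Rh2(4S-MPPIM)4 (1 mol %), CH2Cl2, reflux, slow addition of 22
Reagents that add atoms: none
Why: Intramolecular cyclopropanation of the allylic diazoacetate by the chiral carboxamidate Rh2(4S-MPPIM)4 (dirhodium tetrakis[methyl (4S)-2-oxo-1-(3-phenylpropanoyl)imidazolidine-4-carboxylate]) carries the E geometry into the trans relation of aryl group and lactone CH2, and sets the ring-fusion carbon C5 (the future tetrahydrofuran C3) as S by catalyst-controlled choice of the alkene face.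

Step 17
Reactants: 23 (1R,5S,6S)-6-ArA-3-oxabicyclo[3.1.0]hexan-2-one
Product: 24 (1R,2S,3S)-2-ArA-3-(hydroxymethyl)cyclopropane-1-carboxamide
Conditions: NH3 (7 M in MeOH), rt
Reagents that add atoms: ammonia, N
Why: Ammonolysis of the strained cis-fused lactone gives the hydroxy amide with all three ring centres unchanged.

Step 18
Reactants: 24 (1R,2S,3S)-2-ArA-3-(hydroxymethyl)cyclopropane-1-carboxamide
Product: 25 (1R,2S,3S)-2-ArA-3-(TBDPSO-methyl)cyclopropane-1-carboxamide
Conditions: TBDPSCl, imidazole, DMF, rt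
Reagents that add atoms: tert-butyl(chloro)diphenylsilane, CC(C)(C)[Si](Cl)(c1ccccc1)c1ccccc1
Why: O-Silylation of the primary alcohol (the primary amide does not react) blocks relactonisation and installs the bulky group that later shields one face of the enol ether.

Step 19
Reactants: 25 (1R,2S,3S)-2-ArA-3-(TBDPSO-methyl)cyclopropane-1-carboxamide
Product: 26 (1R,2R,3S)-2-ArA-3-(TBDPSO-methyl)cyclopropane-1-carbonitrile (same spatial arrangement as 25)
Conditions: (CF3CO)2O, Et3N, CH2Cl2, 0 °C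
Reagents that add atoms: none
Why: Dehydration of the primary carboxamide with trifluoroacetic anhydride gives the nitrile, which acidifies the cyclopropane C–H for alkylation and is a latent formyl group.

**Union and end game**

Step 20
Reactants: 26 (1R,2R,3S)-2-ArA-3-(TBDPSO-methyl)cyclopropane-1-carbonitrile; 16 (2S,3R)-2-ArB-3-(benzyloxymethyl)-6-(bromomethyl)-4-methoxy-2,3-dihydro-1-benzofuran
Product: 28 (2R,3S)-2-ArA-1-(DBF-methyl)-3-(TBDPSO-methyl)cyclopropane-1-carbonitrile as both C1 epimers, via lithiated nitrile 27 (not isolated)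
Conditions: LiN(i-Pr)2, THF, −78 °C; then 16, −78 → 0 °C
Reagents that add atoms: none
Why: α-Lithiation of the cyclopropanecarbonitrile and SN2 alkylation by the benzylic bromide forms the quaternary carbon and joins the fragments, and the configuration created here is irrelevant because this carbon becomes sp2 in step 22.

Step 21
Reactants: 28 (2R,3S)-2-ArA-1-(DBF-methyl)-3-(TBDPSO-methyl)cyclopropane-1-carbonitrile
Product: 29 (2R,3S)-2-ArA-1-(DBF-methyl)-3-(TBDPSO-methyl)cyclopropane-1-carbaldehyde as both C1 epimers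
Conditions: i-Bu2AlH (1.5 equiv), toluene, −78 → −20 °C; then aq. tartaric acid
Reagents that add atoms: water, O
Why: The aluminium hydride adds once to the nitrile and the N-aluminio imine is hydrolysed on work-up to the non-enolisable aldehyde.

Step 22
Reactants: 29 (2R,3S)-2-ArA-1-(DBF-methyl)-3-(TBDPSO-methyl)cyclopropane-1-carbaldehyde
Product: 30 (2R,3S)-2-ArA-4-(DBF-methyl)-3-(TBDPSO-methyl)-2,3-dihydrofuran
Conditions: Sc(OTf)3 (10 mol %), 4 Å MS, ClCH2CH2Cl, rt → 50 °C
Reagents that add atoms: none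
Why: Sc(OTf)3 binds the formyl oxygen and, pushed by the 4-methoxy group of the aryl donor, the bond between the formyl-bearing quaternary carbon and the aryl-bearing carbon heterolyses with release of ring strain to a scandium enolate and a quinone-methide-like benzylic cation, which collapses through oxygen; this is the Cloke–Wilson rearrangement of donor–acceptor cyclopropyl carbonyl compounds, the closest known reaction type. The dihydrofuran ring closes by O-alkylation of the enolate, a 5-(enolendo)-exo-trig attack on the cationic benzylic carbon that forms O1–C2. The only new stereocentre, C2, is controlled by the adjacent C3 centre: the planar cation should be captured so that the aryl group ends up trans to the silyloxymethyl group, and because closure is reversible under the Lewis acid the trans isomer is also the one expected to accumulate. The step needs cleavage of the bond to the aryl-bearing carbon and not of the bond to the carbon bearing the silyloxymethyl group, which the electron-rich aryl group secures, and closure through oxygen, which ring strain secures because closure through carbon only regenerates the cyclopropane. Both epimers of 29 give the same enolate since the quaternary carbon becomes sp2 (C4), and C3, set in step 16, is not touched.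

Step 23
Reactants: 30 (2R,3S)-2-ArA-4-(DBF-methyl)-3-(TBDPSO-methyl)-2,3-dihydrofuran
Product: 31 the (2R,3S,4S)-tetrahydrofuran with free phenols and free dihydrobenzofuran CH2OH, TBDPS ether retained at the C3 side chain
Conditions: H2 (1 atm), 10% Pd/C, EtOAc, rt
Reagents that add atoms: none
Why: Syn addition of hydrogen on palladium from the face anti to the adjacent C3 silyloxymethyl group should set C4 with the 3,4-cis relation, and the three benzyl ethers are cleaved by hydrogenolysis in the same operation.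

Step 24
Reactants: 31 the (2R,3S,4S)-tetrahydrofuran TBDPS ether
Product: 32 CNP0242386.1, 5-[(2R,3S,4S)-3-(hydroxymethyl)-4-{[(2S,3R)-2-(4-hydroxy-3-methoxyphenyl)-3-(hydroxymethyl)-4-methoxy-2,3-dihydro-1-benzofuran-6-yl]methyl}oxolan-2-yl]-2-methoxyphenol
Conditions: Bu4NF, THF, 0 °C → rt
Reagents that add atoms: none
Why: Fluoride removes the remaining silyl ether and frees the last primary alcohol without affecting any stereocentre.

**Compound list**

1 | 3,5-dimethoxybenzyl alcohol | COc1cc(CO)cc(OC)c1 | starting material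
2 | 3,5-dimethoxybenzyl TBDPS ether | COc1cc(CO[Si](c2ccccc2)(c2ccccc2)C(C)(C)C)cc(OC)c1 | intermediate
3 | 4-lithio derivative of 2 (lithium between the methoxy groups) | [Li]c1c(OC)cc(CO[Si](c2ccccc2)(c2ccccc2)C(C)(C)C)cc1OC | intermediate (not isolated)
4 | ethyl 2-[2,6-dimethoxy-4-(TBDPSO-methyl)phenyl]-2-oxoacetate | CCOC(=O)C(=O)c1c(OC)cc(CO[Si](c2ccccc2)(c2ccccc2)C(C)(C)C)cc1OC | intermediate
5 | ethyl 2-[2-hydroxy-6-methoxy-4-(TBDPSO-methyl)phenyl]-2-oxoacetate | CCOC(=O)C(=O)c1c(O)cc(CO[Si](c2ccccc2)(c2ccccc2)C(C)(C)C)cc1OC | intermediate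
6 | 4-(benzyloxy)-3-methoxybenzyl alcohol | COc1cc(CO)ccc1OCc1ccccc1 | starting material
7 | 4-(benzyloxy)-3-methoxybenzyl bromide | COc1cc(CBr)ccc1OCc1ccccc1 | intermediate
8 | ethyl 2-[2-(ArB-methoxy)-6-methoxy-4-(TBDPSO-methyl)phenyl]-2-oxoacetate | CCOC(=O)C(=O)c1c(OCc2ccc(OCc3ccccc3)c(OC)c2)cc(CO[Si](c2ccccc2)(c2ccccc2)C(C)(C)C)cc1OC | intermediate
9 | N-tosylhydrazone of 8 | CCOC(=O)C(=NNS(=O)(=O)c1ccc(C)cc1)c1c(OCc2ccc(OCc3ccccc3)c(OC)c2)cc(CO[Si](c2ccccc2)(c2ccccc2)C(C)(C)C)cc1OC | intermediate (not isolated)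
10 | ethyl 2-diazo-2-[2-(ArB-methoxy)-6-methoxy-4-(TBDPSO-methyl)phenyl]acetate | CCOC(=O)C(=[N+]=[N-])c1c(OCc2ccc(OCc3ccccc3)c(OC)c2)cc(CO[Si](c2ccccc2)(c2ccccc2)C(C)(C)C)cc1OC | intermediate
11 | ethyl (2S,3R)-2-ArB-4-methoxy-6-(TBDPSO-methyl)-2,3-dihydro-1-benzofuran-3-carboxylate (2,3-cis) | CC(C)(C)[Si](c1ccccc1)(c1ccccc1)OCc1cc(OC)c2c(c1)O[C@H](c1ccc(OCc3ccccc3)c(OC)c1)[C@@H]2C(=O)OCC | intermediate (not isolated)
12 | ethyl (2S,3S)-2-ArB-4-methoxy-6-(TBDPSO-methyl)-2,3-dihydro-1-benzofuran-3-carboxylate (2,3-trans) | CC(C)(C)[Si](c1ccccc1)(c1ccccc1)OCc1cc(OC)c2c(c1)O[C@H](c1ccc(OCc3ccccc3)c(OC)c1)[C@H]2C(=O)OCC | intermediate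
13 | [(2S,3R)-2-ArB-4-methoxy-6-(TBDPSO-methyl)-2,3-dihydro-1-benzofuran-3-yl]methanol (2,3-trans) | CC(C)(C)[Si](c1ccccc1)(c1ccccc1)OCc1cc(OC)c2c(c1)O[C@H](c1ccc(OCc3ccccc3)c(OC)c1)[C@H]2CO | intermediate
14 | (2S,3R)-2-ArB-3-(benzyloxymethyl)-4-methoxy-6-(TBDPSO-methyl)-2,3-dihydro-1-benzofuran | CC(C)(C)[Si](c1ccccc1)(c1ccccc1)OCc1cc(OC)c2c(c1)O[C@H](c1ccc(OCc3ccccc3)c(OC)c1)[C@H]2COCc1ccccc1 | intermediate
15 | [(2S,3R)-2-ArB-3-(benzyloxymethyl)-4-methoxy-2,3-dihydro-1-benzofuran-6-yl]methanol | OCc1cc(OC)c2c(c1)O[C@H](c1ccc(OCc3ccccc3)c(OC)c1)[C@H]2COCc1ccccc1 | intermediate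
16 | (2S,3R)-2-ArB-3-(benzyloxymethyl)-6-(bromomethyl)-4-methoxy-2,3-dihydro-1-benzofuran | BrCc1cc(OC)c2c(c1)O[C@H](c1ccc(OCc3ccccc3)c(OC)c1)[C@H]2COCc1ccccc1 | intermediate
17 | 3-(benzyloxy)-4-methoxybenzaldehyde | COc1ccc(C=O)cc1OCc1ccccc1 | starting material
18 | ethyl (E)-3-ArA-prop-2-enoate | CCOC(=O)/C=C/c1ccc(OC)c(OCc2ccccc2)c1 | intermediate
19 | (E)-3-ArA-prop-2-en-1-ol | OC/C=C/c1ccc(OC)c(OCc2ccccc2)c1 | intermediate
20 | (E)-3-ArA-prop-2-enyl 3-oxobutanoate | CC(=O)CC(=O)OC/C=C/c1ccc(OC)c(OCc2ccccc2)c1 | intermediate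
21 | (E)-3-ArA-prop-2-enyl 2-diazo-3-oxobutanoate | CC(=O)C(=[N+]=[N-])C(=O)OC/C=C/c1ccc(OC)c(OCc2ccccc2)c1 | intermediate (not isolated)
22 | (E)-3-ArA-prop-2-enyl diazoacetate | [N-]=[N+]=CC(=O)OC/C=C/c1ccc(OC)c(OCc2ccccc2)c1 | intermediate
23 | (1R,5S,6S)-6-ArA-3-oxabicyclo[3.1.0]hexan-2-one (aryl exo, trans to the lactone CH2) | O=C1OC[C@H]2[C@H](c3ccc(OC)c(OCc4ccccc4)c3)[C@@H]12 | intermediate
24 | (1R,2S,3S)-2-ArA-3-(hydroxymethyl)cyclopropane-1-carboxamide (CONH2 cis to CH2OH, aryl trans to both) | NC(=O)[C@H]1[C@@H](CO)[C@@H]1c1ccc(OC)c(OCc2ccccc2)c1 | intermediate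
25 | (1R,2S,3S)-2-ArA-3-(TBDPSO-methyl)cyclopropane-1-carboxamide | NC(=O)[C@H]1[C@@H](CO[Si](c2ccccc2)(c2ccccc2)C(C)(C)C)[C@@H]1c1ccc(OC)c(OCc2ccccc2)c1 | intermediate
26 | (1R,2R,3S)-2-ArA-3-(TBDPSO-methyl)cyclopropane-1-carbonitrile | N#C[C@H]1[C@@H](CO[Si](c2ccccc2)(c2ccccc2)C(C)(C)C)[C@@H]1c1ccc(OC)c(OCc2ccccc2)c1 | intermediate
27 | 1-lithio derivative of 26 | [Li]C1(C#N)[C@@H](CO[Si](c2ccccc2)(c2ccccc2)C(C)(C)C)[C@@H]1c1ccc(OC)c(OCc2ccccc2)c1 | intermediate (not isolated)
28 | (2R,3S)-2-ArA-1-(DBF-methyl)-3-(TBDPSO-methyl)cyclopropane-1-carbonitrile, both C1 epimers | N#CC1(Cc2cc(OC)c3c(c2)O[C@H](c2ccc(OCc4ccccc4)c(OC)c2)[C@H]3COCc2ccccc2)[C@@H](CO[Si](c2ccccc2)(c2ccccc2)C(C)(C)C)[C@@H]1c1ccc(OC)c(OCc2ccccc2)c1 | intermediate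
29 | (2R,3S)-2-ArA-1-(DBF-methyl)-3-(TBDPSO-methyl)cyclopropane-1-carbaldehyde, both C1 epimers | O=CC1(Cc2cc(OC)c3c(c2)O[C@H](c2ccc(OCc4ccccc4)c(OC)c2)[C@H]3COCc2ccccc2)[C@@H](CO[Si](c2ccccc2)(c2ccccc2)C(C)(C)C)[C@@H]1c1ccc(OC)c(OCc2ccccc2)c1 | intermediate
30 | (2R,3S)-2-ArA-4-(DBF-methyl)-3-(TBDPSO-methyl)-2,3-dihydrofuran (aryl trans to the silyloxymethyl group) | COc1ccc([C@@H]2OC=C(Cc3cc(OC)c4c(c3)O[C@H](c3ccc(OCc5ccccc5)c(OC)c3)[C@H]4COCc3ccccc3)[C@H]2CO[Si](c2ccccc2)(c2ccccc2)C(C)(C)C)cc1OCc1ccccc1 | intermediate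
31 | 5-[(2R,3S,4S)-3-(TBDPSO-methyl)-4-{[(2S,3R)-2-(4-hydroxy-3-methoxyphenyl)-3-(hydroxymethyl)-4-methoxy-2,3-dihydro-1-benzofuran-6-yl]methyl}oxolan-2-yl]-2-methoxyphenol | COc1ccc([C@@H]2OC[C@@H](Cc3cc(OC)c4c(c3)O[C@H](c3ccc(O)c(OC)c3)[C@H]4CO)[C@H]2CO[Si](c2ccccc2)(c2ccccc2)C(C)(C)C)cc1O | intermediate
32 | CNP0242386.1, 5-[(2R,3S,4S)-3-(hydroxymethyl)-4-{[(2S,3R)-2-(4-hydroxy-3-methoxyphenyl)-3-(hydroxymethyl)-4-methoxy-2,3-dihydro-1-benzofuran-6-yl]methyl}oxolan-2-yl]-2-methoxyphenol | COc1ccc([C@@H]2OC[C@@H](Cc3cc(OC)c4c(c3)O[C@H](c3ccc(O)c(OC)c3)[C@H]4CO)[C@H]2CO)cc1O | target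

**Count and risks**

Total: 24 steps. Longest linear sequence: 15 steps (steps 1–3, 5–11 and 20–24).

Step 22 (ring expansion). After heterolysis the zwitterion may lose a proton or shift hydride to an open-chain unsaturated aldehyde faster than it closes. In addition, the acid strength needed for a cyclopropane with a single formyl acceptor may degrade the enol ether as it forms. The fallback moves the ring expansion to the carboxylic acid level, where the product is an acid-stable lactone. It sets out from 29. NaClO2, NaH2PO4, 2-methyl-2-butene, t-BuOH–H2O (Pinnick oxidation) should give the cyclopropanecarboxylic acid F1. CF3SO3H (cat.), CH2Cl2, 0 °C, the known acid-induced rearrangement of 2-arylcyclopropanecarboxylic acids to γ-aryl-γ-butyrolactones, should give the butyrolactone F2 with the aryl group trans to the silyloxymethyl group. i-Bu2AlH, CH2Cl2, −78 °C should give the lactol F3, and CH3SO2Cl, Et3N, CH2Cl2, 0 °C → rt dehydrates it to the enol ether, so the route is rejoined at 30.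

Step 23 (hydrogenation). Facial selectivity may be poor, because adsorption on the face anti to the C3 side chain is hindered by the C2 aryl group. Slow saturation of the trisubstituted enol ether may also let hydrogenolysis of the benzylic C2–O1 bond compete. The fallback sets C4 by kinetic protonation of a lactone enolate and then rebuilds the ether ring. It sets out from 29 and passes through the acid F1 and the butyrolactone F2 as described above. LiN(i-Pr)2, THF, −78 °C, then 2,6-di-tert-butyl-4-methylphenol should protonate the enolate anti to the neighbouring side chain and give the 3,4-cis lactone F4. LiBH4, THF should give the diol F5. CH3SO2Cl (1.05 equiv), Et3N, CH2Cl2, −20 °C → rt mesylates the primary hydroxyl, which the benzylic hydroxyl displaces (5-exo-tet, retention at C2) to give the tribenzyl tetrahydrofuran F6. H2, 10% Pd/C, EtOAc then only has to remove the benzyl groups, and the route is rejoined at 31.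

Step 7 (C–H insertion). Enantiofacial discrimination may be weak, since the second ortho substituent twists the aryl ring out of the carbene plane, and insertion into the methoxy C–H bonds may compete. The fallback is racemic insertion followed by resolution. It sets out from 10. Rh2(OAc)4 (1 mol %), CH2Cl2, rt, then NaOEt, EtOH should give the racemic trans ester, that is 12 together with the enantiomeric trans ester F8, by way of 11 and the enantiomeric cis ester F7. LiBH4 then gives 13 together with the enantiomeric alcohol F9. Preparative chromatography on a chiral stationary phase (cellulose tris(3,5-dimethylphenylcarbamate), CO2–MeOH) separates the two, and the route is rejoined at 13.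

**Further compounds**

F1 | step 22 | (2R,3S)-2-ArA-1-(DBF-methyl)-3-(TBDPSO-methyl)cyclopropane-1-carboxylic acid, both C1 epimers | OC(=O)C1(Cc2cc(OC)c3c(c2)O[C@H](c2ccc(OCc4ccccc4)c(OC)c2)[C@H]3COCc2ccccc2)[C@@H](CO[Si](c2ccccc2)(c2ccccc2)C(C)(C)C)[C@@H]1c1ccc(OC)c(OCc2ccccc2)c1
F2 | step 22 | (4S,5R)-5-ArA-3-(DBF-methyl)-4-(TBDPSO-methyl)oxolan-2-one, C3 epimers | COc1ccc([C@@H]2OC(=O)C(Cc3cc(OC)c4c(c3)O[C@H](c3ccc(OCc5ccccc5)c(OC)c3)[C@H]4COCc3ccccc3)[C@H]2CO[Si](c2ccccc2)(c2ccccc2)C(C)(C)C)cc1OCc1ccccc1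
F3 | step 22 | (4S,5R)-5-ArA-3-(DBF-methyl)-4-(TBDPSO-methyl)oxolan-2-ol, C2 and C3 epimers | COc1ccc([C@@H]2OC(O)C(Cc3cc(OC)c4c(c3)O[C@H](c3ccc(OCc5ccccc5)c(OC)c3)[C@H]4COCc3ccccc3)[C@H]2CO[Si](c2ccccc2)(c2ccccc2)C(C)(C)C)cc1OCc1ccccc1
F4 | step 23 | (3S,4S,5R)-5-ArA-3-(DBF-methyl)-4-(TBDPSO-methyl)oxolan-2-one (3,4-cis, 4,5-trans) | COc1ccc([C@@H]2OC(=O)[C@@H](Cc3cc(OC)c4c(c3)O[C@H](c3ccc(OCc5ccccc5)c(OC)c3)[C@H]4COCc3ccccc3)[C@H]2CO[Si](c2ccccc2)(c2ccccc2)C(C)(C)C)cc1OCc1ccccc1
F5 | step 23 | (1R,2S,3S)-1-ArA-3-(DBF-methyl)-2-(TBDPSO-methyl)butane-1,4-diol | COc1ccc([C@H](O)[C@H](CO[Si](c2ccccc2)(c2ccccc2)C(C)(C)C)[C@H](Cc2cc(OC)c3c(c2)O[C@H](c2ccc(OCc4ccccc4)c(OC)c2)[C@H]3COCc2ccccc2)CO)cc1OCc1ccccc1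
F6 | step 23 | (2R,3S,4S)-2-ArA-4-(DBF-methyl)-3-(TBDPSO-methyl)oxolane | COc1ccc([C@@H]2OC[C@@H](Cc3cc(OC)c4c(c3)O[C@H](c3ccc(OCc5ccccc5)c(OC)c3)[C@H]4COCc3ccccc3)[C@H]2CO[Si](c2ccccc2)(c2ccccc2)C(C)(C)C)cc1OCc1ccccc1
F7 | step 7 | ethyl (2R,3S)-2-ArB-4-methoxy-6-(TBDPSO-methyl)-2,3-dihydro-1-benzofuran-3-carboxylate (enantiomer of 11) | CC(C)(C)[Si](c1ccccc1)(c1ccccc1)OCc1cc(OC)c2c(c1)O[C@@H](c1ccc(OCc3ccccc3)c(OC)c1)[C@H]2C(=O)OCC
F8 | step 7 | ethyl (2R,3R)-2-ArB-4-methoxy-6-(TBDPSO-methyl)-2,3-dihydro-1-benzofuran-3-carboxylate (enantiomer of 12) | CC(C)(C)[Si](c1ccccc1)(c1ccccc1)OCc1cc(OC)c2c(c1)O[C@@H](c1ccc(OCc3ccccc3)c(OC)c1)[C@@H]2C(=O)OCC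
F9 | step 7 | [(2R,3S)-2-ArB-4-methoxy-6-(TBDPSO-methyl)-2,3-dihydro-1-benzofuran-3-yl]methanol (enantiomer of 13) | CC(C)(C)[Si](c1ccccc1)(c1ccccc1)OCc1cc(OC)c2c(c1)O[C@@H](c1ccc(OCc3ccccc3)c(OC)c1)[C@@H]2CO
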